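**Plan**

- Locants per half: ring A = N5, C4, C3 (methyl), C2 (ketone), C1, C10; ring B = N5, C6 to C10; chain a to e runs from C9 to C1 of the other half. The C2 ketone lies 1,4 to chain carbon d across C1 and e, so with d as an ester carbon C1–C2 is the bond an acyl anion at C2 makes by adding to a C1=e enoate.
- Cuts, in retrosynthetic order: both c–d chain bonds (the twofold-symmetric 16-membered ring falls into two identical halves), then C1–C2 (intramolecular Stetter), N5–C4 (aza-Michael to methacrolein), C1=e (Wittig), the ring B hydrogens (pyridine hydrogenation) and C9–a (Sonogashira).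
- Forward: ring B from a 3-alkynylpicolinate, ring A by the Stetter closure of the 4-piperidone, then the macrocycle by head-to-tail double Wittig of a monomer with the aldehyde at c and the ylide at d; hydrogenation and ketal removal finish.
- Stereochemistry: C9/C10 cis from syn hydrogenation of the pyridine, absolute configuration by resolution of the cis amino ester; C1 and C3, both α to the C2 ketone, by equilibration to the all-equatorial ring A.

Key step: step 9

Remark (resolution): the enantiomer of the acid that gives the less soluble salt with the (2R,3R)-amine is the one used.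
Remark (aldehyde 12): the aza-Michael step cannot control the formyl-bearing carbon, so 12 is carried as both epimers there; this carbon becomes the enolisable C3.
Remark (roles of the chains): the phosphonium group is put on the C1 chain (carbon d) and the aldehyde on the C9 chain (carbon c), because a leaving group on the axial C9 chain would sit beside the nitrogen lone pair and alkylate it.
TBS = tert-butyldimethylsilyl; Alloc = allyloxycarbonyl.

**Route**

Step 1
Reactants: 1 methyl 3-bromopicolinate; 2 tert-butyldimethyl(prop-2-ynyloxy)silane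
Product: 3 methyl 3-[3-(TBS-oxy)prop-1-ynyl]pyridine-2-carboxylate
Conditions: PdCl2(PPh3)2 (cat.), CuI (cat.), Et3N, THF, 50 °C
Reagents that add atoms: none
Why: Sonogashira coupling; the bromide ortho to the ester on the electron-poor pyridine should undergo oxidative addition readily, and silyl propargyl ethers are standard alkyne partners.

Step 2
Reactants: 3 methyl 3-[3-(TBS-oxy)prop-1-ynyl]pyridine-2-carboxylate
Product: 4 (±)-methyl cis-3-[3-(TBS-oxy)propyl]piperidine-2-carboxylate
Conditions: H2 (5 bar), PtO2, MeOH–AcOH (10:1), rt; aq. NaHCO3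
Reagents that add atoms: none
Why: Heterogeneous hydrogenation; the alkyne is saturated first and the protonated picolinate ring then takes up hydrogen from the catalyst face it lies on, so the hydrogens at the future C9 and C10 arrive syn and the cis isomer should predominate, while the dilute acetic acid should spare the silyl ether.

Step 3
Reactants: 4 (±)-methyl cis-3-[3-(TBS-oxy)propyl]piperidine-2-carboxylate
Product: 5 methyl (2R,3R)-3-[3-(TBS-oxy)propyl]piperidine-2-carboxylate
Conditions: O,O'-di-p-toluoyltartaric acid (whichever enantiomer gives 5), MeOH–EtOAc, recrystallisation; aq. NaHCO3, CH2Cl2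
Reagents that add atoms: none
Why: Classical resolution by crystallisation of diastereomeric salts, as is routine for pipecolate and nipecotate esters; it fixes the absolute configuration of the future C9 and C10.

Step 4
Reactants: 5 methyl (2R,3R)-3-[3-(TBS-oxy)propyl]piperidine-2-carboxylate
Product: 6 1-allyl 2-methyl (2R,3R)-3-[3-(TBS-oxy)propyl]piperidine-1,2-dicarboxylate
Conditions: allyl chloroformate, Et3N, CH2Cl2, 0 °C to rt
Reagents that add atoms: allyl chloroformate, C=CCOC(=O)Cl
Why: Carbamate formation at the secondary amine; Alloc is chosen over Boc because its later removal is neutral and leaves the silyl ether and the enoate alone, and the carbamate tames the α-amino aldehyde to come.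

Step 5
Reactants: 6 1-allyl 2-methyl (2R,3R)-3-[3-(TBS-oxy)propyl]piperidine-1,2-dicarboxylate
Product: 7 allyl (2R,3R)-3-[3-(TBS-oxy)propyl]-2-formylpiperidine-1-carboxylate
Conditions: i-Bu2AlH, toluene, −78 °C; MeOH, aq. potassium sodium tartrate
Reagents that add atoms: none
Why: Partial reduction of the methyl ester through the tetrahedral aluminate, stable at −78 °C; the cis arrangement (axial formyl next to the carbamate, equatorial C3 chain) is the one A(1,3) strain favours, so epimerisation at C2 has no driving force.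

Step 6
Reactants: 7 allyl (2R,3R)-3-[3-(TBS-oxy)propyl]-2-formylpiperidine-1-carboxylate; 8 ethyl (triphenylphosphoranylidene)acetate
Product: 9 allyl (2R,3R)-3-[3-(TBS-oxy)propyl]-2-[(E)-3-ethoxy-3-oxoprop-1-enyl]piperidine-1-carboxylate
Conditions: CH2Cl2, rt
Reagents that add atoms: none
Why: Wittig olefination with a stabilised ylide, which should give the (E)-enoate (C1=e, ester carbon d) under non-basic conditions that leave the α-stereocentre untouched.

Step 7
Reactants: 9 allyl (2R,3R)-3-[3-(TBS-oxy)propyl]-2-[(E)-3-ethoxy-3-oxoprop-1-enyl]piperidine-1-carboxylate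
Product: 10 ethyl (E)-3-[(2R,3R)-3-[3-(TBS-oxy)propyl]piperidin-2-yl]prop-2-enoate
Conditions: Pd(PPh3)4 (cat.), morpholine, THF, rt
Reagents that add atoms: none
Why: Tsuji–Trost deallylation; the zerovalent palladium complex ionises the allyl carbamate, morpholine takes up the allyl group and the carbamic acid loses CO2, all under neutral conditions.

Step 8
Reactants: 10 ethyl (E)-3-[(2R,3R)-3-[3-(TBS-oxy)propyl]piperidin-2-yl]prop-2-enoate; 11 methacrolein
Product: 12 ethyl (E)-3-[(2R,3R)-3-[3-(TBS-oxy)propyl]-1-(2-methyl-3-oxopropyl)piperidin-2-yl]prop-2-enoate (both epimers at the formyl-bearing carbon)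
Conditions: methacrolein (2 equiv), CH2Cl2, rt; volatiles removed below 25 °C, crude product used at once
Reagents that add atoms: none
Why: Aza-Michael addition of the secondary amine to the enal, which brings in C4, C3, the methyl group and C2 in one bond formation; the uncontrolled centre is later the enolisable C3.

Step 9
Reactants: 12 ethyl (E)-3-[(2R,3R)-3-[3-(TBS-oxy)propyl]-1-(2-methyl-3-oxopropyl)piperidin-2-yl]prop-2-enoate
Product: 13 ethyl 2-[(1R,3S,9R,9aR)-9-[3-(TBS-oxy)propyl]-3-methyl-2-oxooctahydro-2H-quinolizin-1-yl]acetate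
Conditions: 2-(pentafluorophenyl)-6,7-dihydro-5H-pyrrolo[2,1-c][1,2,4]triazol-2-ium tetrafluoroborate (20 mol%), KN(SiMe3)2 (20 mol%), toluene, rt to 40 °C; then DBU (0.3 equiv), rt
Reagents that add atoms: none
Why: Intramolecular Stetter reaction: the triazolylidene adds to the C2 aldehyde, proton transfer gives the Breslow intermediate, this acyl anion equivalent adds to the enoate β-carbon C1, and proton transfer with loss of the carbene leaves the C2 ketone. The closest known reaction type is the triazolium-catalysed cyclisation of aliphatic aldehydes onto tethered enoates, nitrogen-tethered cases included. Ring A (N5, C4, C3, C2, C1, C10) closes in the 6-exo-trig mode with the C1=e bond exocyclic. C1 is the new stereocentre and, like C3, is α to the ketone; the DBU treatment should bring both substituents equatorial on the chair of ring A (H1 trans to H10, methyl cis to the C1 chain) under control of the fixed C10 centre. The step needs the acyl anion addition to outpace benzoin and aldol reactions and retro-aza-Michael loss of methacrolein; the α-branch of the aldehyde slows self-condensation, ring B holds aldehyde and enoate within reach, and only catalytic base is present.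

Step 10
Reactants: 13 ethyl 2-[(1R,3S,9R,9aR)-9-[3-(TBS-oxy)propyl]-3-methyl-2-oxooctahydro-2H-quinolizin-1-yl]acetate
Product: 14 ethyl 2-[(1R,3S,9R,9aR)-9-[3-(TBS-oxy)propyl]-2,2-(ethylenedioxy)-3-methyloctahydro-2H-quinolizin-1-yl]acetate
Conditions: 1,2-bis(trimethylsilyloxy)ethane, TMSOTf (1.5 equiv), CH2Cl2, −78 to −10 °C; pyridine, aq. NaHCO3
Reagents that add atoms: 1,2-bis(trimethylsilyloxy)ethane, C[Si](C)(C)OCCO[Si](C)(C)C
Why: Noyori ketalisation by silyl transfer, run cold and aprotic so that the silyl ether survives and C1 and C3 are not disturbed (the excess TMSOTf allows for the basic nitrogen); the ketal blocks reduction and enolisation of C2 in the steps that follow.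

Step 11
Reactants: 14 ethyl 2-[(1R,3S,9R,9aR)-9-[3-(TBS-oxy)propyl]-2,2-(ethylenedioxy)-3-methyloctahydro-2H-quinolizin-1-yl]acetate
Product: 15 2-[(1R,3S,9R,9aR)-9-[3-(TBS-oxy)propyl]-2,2-(ethylenedioxy)-3-methyloctahydro-2H-quinolizin-1-yl]ethanol
Conditions: LiAlH4, THF, 0 °C; H2O, aq. NaOH
Reagents that add atoms: none
Why: Hydride reduction of the ester to the primary alcohol at chain carbon d; ketal, silyl ether and tertiary amine are inert to LiAlH4.

Step 12
Reactants: 15 2-[(1R,3S,9R,9aR)-9-[3-(TBS-oxy)propyl]-2,2-(ethylenedioxy)-3-methyloctahydro-2H-quinolizin-1-yl]ethanol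
Product: 16 (1R,3S,9R,9aR)-1-(2-bromoethyl)-9-[3-(TBS-oxy)propyl]-2,2-(ethylenedioxy)-3-methyloctahydro-2H-quinolizine
Conditions: CBr4, PPh3, 2,6-lutidine, CH2Cl2, 0 °C
Reagents that add atoms: carbon tetrabromide, BrC(Br)(Br)Br
Why: Appel reaction, SN2 displacement at the primary alkoxyphosphonium carbon; the bromoethyl chain is equatorial at C1 and points away from the axial nitrogen lone pair, so closure to a bridged ammonium salt would require a ring A flip that puts the C1 chain and the C3 methyl group both axial.

Step 13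
Reactants: 16 (1R,3S,9R,9aR)-1-(2-bromoethyl)-9-[3-(TBS-oxy)propyl]-2,2-(ethylenedioxy)-3-methyloctahydro-2H-quinolizine
Product: 18 [2-[(1R,3S,9R,9aR)-2,2-(ethylenedioxy)-9-(3-hydroxypropyl)-3-methyloctahydro-2H-quinolizin-1-yl]ethyl]triphenylphosphonium bromide, via silyl ether phosphonium bromide 17 (not isolated)
Conditions: PPh3 (4 equiv), MeCN, 80 °C; then 48% aq. HF, MeCN, 0 °C to rt; aq. NaHCO3, aq. NaBr wash
Reagents that add atoms: triphenylphosphine, c1ccc(cc1)P(c1ccccc1)c1ccccc1
Why: SN2 quaternisation of PPh3 by the primary bromide (the nitrogen is screened by the axial C9 chain and PPh3 is in excess), then acidic fluoride cleavage of the silyl ether, which the ketal should survive because the protonated nitrogen disfavours the oxocarbenium ion at C2.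

Step 14
Reactants: 18 [2-[(1R,3S,9R,9aR)-2,2-(ethylenedioxy)-9-(3-hydroxypropyl)-3-methyloctahydro-2H-quinolizin-1-yl]ethyl]triphenylphosphonium bromide
Product: 19 [2-[(1R,3S,9R,9aR)-2,2-(ethylenedioxy)-3-methyl-9-(3-oxopropyl)octahydro-2H-quinolizin-1-yl]ethyl]triphenylphosphonium bromide
Conditions: (COCl)2, DMSO, CH2Cl2, −78 °C; Et3N, −78 to 0 °C; used crude
Reagents that add atoms: none
Why: Swern oxidation of the primary alcohol at chain carbon c, known to tolerate hydroxyalkylphosphonium salts and tertiary amines; Et3N is too weak to form the ylide, and the ketal rules out an aldol between C1 and the new aldehyde.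

Step 15
Reactants: 19 [2-[(1R,3S,9R,9aR)-2,2-(ethylenedioxy)-3-methyl-9-(3-oxopropyl)octahydro-2H-quinolizin-1-yl]ethyl]triphenylphosphonium bromide (two molecules)
Product: 20 macrocyclic (Z,Z)-diene bis(ethylene ketal): two (1R,3S,9S,9aR)-2,2-(ethylenedioxy)-3-methyloctahydro-2H-quinolizine units joined twice, C9 of each to C1 of the other, by a CH2CH2CH=CHCH2 chain with the double bond between c and d
Conditions: KN(SiMe3)2 (1.05 equiv), THF (0.01 M in 19), −78 °C to rt
Reagents that add atoms: none
Why: Wittig reaction run as a head-to-tail cyclodimerisation; the non-stabilised ylide at d of one molecule adds to the aldehyde at c of another and the open dimer closes the 16-membered ring by the same reaction, the two identical halves giving the twofold-symmetric product, with the alkene geometry of no consequence (the C9 descriptor changes by priority only).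

Step 16
Reactants: 20 macrocyclic (Z,Z)-diene bis(ethylene ketal)
Product: 21 saturated macrocyclic bis(ethylene ketal): the same two units joined by pentamethylene chains
Conditions: H2 (1 atm), 10% Pd/C, EtOAc–MeOH, rt
Reagents that add atoms: none
Why: Catalytic hydrogenation of two disubstituted alkenes; ketals and tertiary amines are unaffected and no stereocentre is made or touched.

Step 17
Reactants: 21 saturated macrocyclic bis(ethylene ketal)
Product: 22 target CNP0268544.6: two (1R,3S,9S,9aR)-3-methyloctahydro-2H-quinolizin-2-one units joined twice, C9 to C1 of the other, by pentamethylene chains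
Conditions: 2 M aq. HCl–THF (1:1), 50 °C; then K2CO3 to pH 10, MeOH, rt
Reagents that add atoms: water, O
Why: Acid-catalysed ketal hydrolysis frees both C2 ketones, and the mild base treatment lets C1 and C3 settle in the equatorial arrangement set in step 9; the temperature is kept moderate to avoid retro-Mannich opening at C10.

**Compound list**

1 | methyl 3-bromopicolinate | COC(=O)c1ncccc1Br | starting material
2 | tert-butyldimethyl(prop-2-ynyloxy)silane | C#CCO[Si](C)(C)C(C)(C)C | starting material
3 | methyl 3-[3-(tert-butyldimethylsilyloxy)prop-1-ynyl]pyridine-2-carboxylate | COC(=O)c1ncccc1C#CCO[Si](C)(C)C(C)(C)C | intermediate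
4 | (±)-methyl cis-3-[3-(tert-butyldimethylsilyloxy)propyl]piperidine-2-carboxylate (racemate; one enantiomer drawn) | N1CCC[C@H](CCCO[Si](C)(C)C(C)(C)C)[C@@H]1C(=O)OC | intermediate
5 | methyl (2R,3R)-3-[3-(tert-butyldimethylsilyloxy)propyl]piperidine-2-carboxylate | N1CCC[C@H](CCCO[Si](C)(C)C(C)(C)C)[C@@H]1C(=O)OC | intermediate
6 | 1-allyl 2-methyl (2R,3R)-3-[3-(tert-butyldimethylsilyloxy)propyl]piperidine-1,2-dicarboxylate | C=CCOC(=O)N1CCC[C@H](CCCO[Si](C)(C)C(C)(C)C)[C@@H]1C(=O)OC | intermediate
7 | allyl (2R,3R)-3-[3-(tert-butyldimethylsilyloxy)propyl]-2-formylpiperidine-1-carboxylate | C=CCOC(=O)N1CCC[C@H](CCCO[Si](C)(C)C(C)(C)C)[C@@H]1C=O | intermediate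
8 | ethyl (triphenylphosphoranylidene)acetate | CCOC(=O)C=P(c1ccccc1)(c1ccccc1)c1ccccc1 | starting material
9 | allyl (2R,3R)-3-[3-(tert-butyldimethylsilyloxy)propyl]-2-[(E)-3-ethoxy-3-oxoprop-1-enyl]piperidine-1-carboxylate | C=CCOC(=O)N1CCC[C@H](CCCO[Si](C)(C)C(C)(C)C)[C@@H]1/C=C/C(=O)OCC | intermediate
10 | ethyl (E)-3-[(2R,3R)-3-[3-(tert-butyldimethylsilyloxy)propyl]piperidin-2-yl]prop-2-enoate | N1CCC[C@H](CCCO[Si](C)(C)C(C)(C)C)[C@@H]1/C=C/C(=O)OCC | intermediate
11 | methacrolein | CC(=C)C=O | starting material
12 | ethyl (E)-3-[(2R,3R)-3-[3-(tert-butyldimethylsilyloxy)propyl]-1-(2-methyl-3-oxopropyl)piperidin-2-yl]prop-2-enoate, both epimers at the formyl-bearing carbon | O=CC(C)CN1CCC[C@H](CCCO[Si](C)(C)C(C)(C)C)[C@@H]1/C=C/C(=O)OCC | intermediate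
13 | ethyl 2-[(1R,3S,9R,9aR)-9-[3-(tert-butyldimethylsilyloxy)propyl]-3-methyl-2-oxooctahydro-2H-quinolizin-1-yl]acetate | C[C@H]1CN2CCC[C@H](CCCO[Si](C)(C)C(C)(C)C)[C@@H]2[C@@H](CC(=O)OCC)C1=O | intermediate
14 | ethyl 2-[(1R,3S,9R,9aR)-9-[3-(tert-butyldimethylsilyloxy)propyl]-2,2-(ethylenedioxy)-3-methyloctahydro-2H-quinolizin-1-yl]acetate | C[C@H]1CN2CCC[C@H](CCCO[Si](C)(C)C(C)(C)C)[C@@H]2[C@@H](CC(=O)OCC)C13OCCO3 | intermediate
15 | 2-[(1R,3S,9R,9aR)-9-[3-(tert-butyldimethylsilyloxy)propyl]-2,2-(ethylenedioxy)-3-methyloctahydro-2H-quinolizin-1-yl]ethanol | C[C@H]1CN2CCC[C@H](CCCO[Si](C)(C)C(C)(C)C)[C@@H]2[C@@H](CCO)C13OCCO3 | intermediate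
16 | (1R,3S,9R,9aR)-1-(2-bromoethyl)-9-[3-(tert-butyldimethylsilyloxy)propyl]-2,2-(ethylenedioxy)-3-methyloctahydro-2H-quinolizine | C[C@H]1CN2CCC[C@H](CCCO[Si](C)(C)C(C)(C)C)[C@@H]2[C@@H](CCBr)C13OCCO3 | intermediate
17 | [2-[(1R,3S,9R,9aR)-9-[3-(tert-butyldimethylsilyloxy)propyl]-2,2-(ethylenedioxy)-3-methyloctahydro-2H-quinolizin-1-yl]ethyl]triphenylphosphonium bromide (not isolated) | C[C@H]1CN2CCC[C@H](CCCO[Si](C)(C)C(C)(C)C)[C@@H]2[C@@H](CC[P+](c4ccccc4)(c4ccccc4)c4ccccc4)C13OCCO3.[Br-] | intermediate
18 | [2-[(1R,3S,9R,9aR)-2,2-(ethylenedioxy)-9-(3-hydroxypropyl)-3-methyloctahydro-2H-quinolizin-1-yl]ethyl]triphenylphosphonium bromide | C[C@H]1CN2CCC[C@H](CCCO)[C@@H]2[C@@H](CC[P+](c4ccccc4)(c4ccccc4)c4ccccc4)C13OCCO3.[Br-] | intermediate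
19 | [2-[(1R,3S,9R,9aR)-2,2-(ethylenedioxy)-3-methyl-9-(3-oxopropyl)octahydro-2H-quinolizin-1-yl]ethyl]triphenylphosphonium bromide | C[C@H]1CN2CCC[C@H](CCC=O)[C@@H]2[C@@H](CC[P+](c4ccccc4)(c4ccccc4)c4ccccc4)C13OCCO3.[Br-] | intermediate
20 | macrocyclic (Z,Z)-diene bis(ethylene ketal), each half (1R,3S,9S,9aR), C9 linked to C1 of the other half by CH2CH2CH=CHCH2 | C[C@H]1CN2CCC[C@@H]3CC/C=C\C[C@H]4C6(OCCO6)[C@@H](C)CN5CCC[C@H](CC/C=C\C[C@@H](C17OCCO7)[C@@H]32)[C@H]45 | intermediate
21 | saturated macrocyclic bis(ethylene ketal), each half (1R,3S,9S,9aR), pentamethylene links | C[C@H]1CN2CCC[C@@H]3CCCCC[C@H]4C6(OCCO6)[C@@H](C)CN5CCC[C@H](CCCCC[C@@H](C17OCCO7)[C@@H]32)[C@H]45 | intermediate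
22 | CNP0268544.6, macrocyclic bis(3-methylquinolizidin-2-one), each half (1R,3S,9S,9aR) | C[C@H]1CN2CCC[C@@H]3CCCCC[C@H]4C(=O)[C@@H](C)CN5CCC[C@H](CCCCC[C@@H](C1=O)[C@@H]32)[C@H]45 | target

**Step count and risks**

Total step count: 17. Longest linear sequence: 17 steps (1 to 22); 2, 8 and 11 are commercial and enter directly.

Steps most likely to fail:

1. Step 15 (Wittig cyclodimerisation). Ring closure within one molecule, where the C9 and C1 chains of the same half meet to an eight-membered cycloalkene, or chain growth to open oligomers may outrun the second, ring-forming olefination. The fallback joins the halves one bond at a time; it sets out from 16 and 17 and comes back at 20. Bromide 16 is desilylated with aq. HF in MeCN to (1R,3S,9R,9aR)-1-(2-bromoethyl)-2,2-(ethylenedioxy)-9-(3-hydroxypropyl)-3-methyloctahydro-2H-quinolizine F1, and Swern oxidation gives the corresponding 9-(3-oxopropyl) bromo aldehyde F2. Salt 17, this time isolated before desilylation, is converted into its ylide with KN(SiMe3)2 in THF at −78 °C and condensed with F2. This should give the open-chain dimer F3, with one (Z)-c=d alkene, the silyl ether on one half and the primary bromide on the other. PPh3 in MeCN at 80 °C then gives the silyl ether phosphonium bromide F4, aq. HF the hydroxy phosphonium bromide F5, and Swern oxidation the aldehyde phosphonium bromide F6. Slow addition of F6 to KN(SiMe3)2 in THF at high dilution closes the 16-membered ring to 20; at this stage no eight-membered closure is possible, because the other c–d pair is already joined.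

2. Step 9 (Stetter closure). The β-amino aldehyde may fragment by retro-aza-Michael loss of methacrolein, the base may move the enoate double bond towards nitrogen with loss of the C10 configuration, or the aldehyde may be used up in aldol or benzoin pathways before the hindered acyl anion equivalent adds. The fallback forms the same C1–C2 bond by an acyl radical instead of a carbene adduct; it sets out from 12 and comes back at 13. Pinnick oxidation of 12 (NaClO2, NaH2PO4, 2-methylbut-2-ene, t-BuOH–H2O) gives 3-[(2R,3R)-3-[3-(TBS-oxy)propyl]-2-[(E)-3-ethoxy-3-oxoprop-1-enyl]piperidin-1-yl]-2-methylpropanoic acid F7. Diphenyl diselenide and PBu3 in CH2Cl2 convert it into the Se-phenyl selenoester F8. Bu3SnH and AIBN in benzene at 80 °C generate the acyl radical, which should add 6-exo-trig to the enoate; DBU equilibration then gives 13.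

3. Step 3 (resolution). Neither diastereomeric salt of the lipophilic silyl ether may crystallise, or the salts may crystallise together without enrichment. The fallback separates the enantiomers by chromatography one step later; it sets out from 4 and comes back at 6. Racemic 4 is acylated as in step 4 to racemic 1-allyl 2-methyl cis-3-[3-(TBS-oxy)propyl]piperidine-1,2-dicarboxylate F9. Preparative supercritical-fluid chromatography on an amylose tris(3,5-dimethylphenylcarbamate) phase (CO2–MeOH) then delivers the (2R,3R)-enantiomer, which is 6.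

**Further compounds**

F1 | step 15 | (1R,3S,9R,9aR)-1-(2-bromoethyl)-2,2-(ethylenedioxy)-9-(3-hydroxypropyl)-3-methyloctahydro-2H-quinolizine | C[C@H]1CN2CCC[C@H](CCCO)[C@@H]2[C@@H](CCBr)C13OCCO3
F2 | step 15 | 3-[(1R,3S,9R,9aR numbering as in 16: 1-(2-bromoethyl)-2,2-(ethylenedioxy)-3-methyloctahydro-2H-quinolizin-9-yl]propanal (bromo aldehyde) | C[C@H]1CN2CCC[C@H](CCC=O)[C@@H]2[C@@H](CCBr)C13OCCO3
F3 | step 15 | open-chain dimer: C1 chain of the silyl ether half linked by (Z)-CH2CH=CHCH2CH2 to C9 of the bromoethyl half, both ketals in place | C[C@H]1CN2CCC[C@H](CCCO[Si](C)(C)C(C)(C)C)[C@@H]2[C@@H](C/C=C\CC[C@H]5CCCN6C[C@H](C)C7(OCCO7)[C@H](CCBr)[C@@H]56)C13OCCO3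
F4 | step 15 | open-chain dimer, triphenylphosphonium bromide in place of the bromide, silyl ether retained | C[C@H]1CN2CCC[C@H](CCCO[Si](C)(C)C(C)(C)C)[C@@H]2[C@@H](C/C=C\CC[C@H]5CCCN6C[C@H](C)C7(OCCO7)[C@H](CC[P+](c8ccccc8)(c8ccccc8)c8ccccc8)[C@@H]56)C13OCCO3.[Br-]
F5 | step 15 | open-chain dimer, hydroxy phosphonium bromide | C[C@H]1CN2CCC[C@H](CCCO)[C@@H]2[C@@H](C/C=C\CC[C@H]5CCCN6C[C@H](C)C7(OCCO7)[C@H](CC[P+](c8ccccc8)(c8ccccc8)c8ccccc8)[C@@H]56)C13OCCO3.[Br-]
F6 | step 15 | open-chain dimer, aldehyde phosphonium bromide | C[C@H]1CN2CCC[C@H](CCC=O)[C@@H]2[C@@H](C/C=C\CC[C@H]5CCCN6C[C@H](C)C7(OCCO7)[C@H](CC[P+](c8ccccc8)(c8ccccc8)c8ccccc8)[C@@H]56)C13OCCO3.[Br-]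
F7 | step 9 | 3-[(2R,3R)-3-[3-(tert-butyldimethylsilyloxy)propyl]-2-[(E)-3-ethoxy-3-oxoprop-1-enyl]piperidin-1-yl]-2-methylpropanoic acid, both epimers at the methyl-bearing carbon | OC(=O)C(C)CN1CCC[C@H](CCCO[Si](C)(C)C(C)(C)C)[C@@H]1/C=C/C(=O)OCC
F8 | step 9 | Se-phenyl 3-[(2R,3R)-3-[3-(tert-butyldimethylsilyloxy)propyl]-2-[(E)-3-ethoxy-3-oxoprop-1-enyl]piperidin-1-yl]-2-methylpropaneselenoate, both epimers at the methyl-bearing carbon | O=C([Se]c1ccccc1)C(C)CN2CCC[C@H](CCCO[Si](C)(C)C(C)(C)C)[C@@H]2/C=C/C(=O)OCC
F9 | step 3 | (±)-1-allyl 2-methyl cis-3-[3-(tert-butyldimethylsilyloxy)propyl]piperidine-1,2-dicarboxylate (racemate; one enantiomer drawn) | C=CCOC(=O)N1CCC[C@H](CCCO[Si](C)(C)C(C)(C)C)[C@@H]1C(=O)OC
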